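| flask | substrate | coupling partner | precatalyst | remark | time |
|---|---|---|---|---|---|
| Friday's | 0.050 M | 0.0525 M | 70 µM | the very flask that is asked about, followed so far |  |
| flask | 0.050 M | 0.0525 M | 70 µM |  | 6.0 h |
Friday's run (percent of the substrate charged)

| time / min | open intermediate / % | product / % | substrate / % |
|---|---|---|---|
| 8.00 | 16.8 | 0.8 | 82.0 |
| 15.0 | 32.9 | 8.3 | 57.8 |
| 30.0 | 43.9 | 30.0 | 25.6 |
| 60.0 | 33.4 | 61.1 | 4.8 |
| 120 | 16.4 | 82.6 | 0.1 |

(each reading ± 0.3 percentage points)
- time up to 6.0 h at which open intermediate stands highest
- the amount of open intermediate, in percent of the substrate charged, at that time
- earliest time at which at least nineteen twentieths of that best amount are there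
- latest time at which they still are

**Race number.** Freeze the catalyst level and treat Friday's flask as two pseudo-first-order steps in series: substrate to open intermediate, then open intermediate to product. Between 30.0 min and 60.0 min, substrate falls with a constant of 0.0558 min⁻¹. Product gain per open intermediate over that interval, scaled on the assumption that it follows the coupling partner up to the full charge, gives a use constant of 0.0474 min⁻¹. Their quotient is 1.18, the race number: the constant for making open intermediate against the constant for using it at the full charge of coupling partner.

**Peak height.** For two such steps, the peak of open intermediate is the race number raised to the power one over (one minus the race number), here 39.8% of the substrate charged. Friday's reading of 43.9% at 30.0 min stands higher, so one number isn't enough. From the product read at that time, the coupling partner in Friday's flask stands at 71.4% of its charge, and dividing the race number by that share gives 1.65 and a reckoned peak of 46.3%. The two reckoned peaks stand on either side of that reading.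

**Forecast.** The forecast reasons “Friday's run is this same flask, so I read the answer from its curve.” It gives 44% of open intermediate at 0.49 h, with the window from 0.38 h to 0.68 h.

**Result.** The flask gives 44.0% of open intermediate at 0.501 h, with the window from 0.370 h to 0.679 h.

    substrate + free catalyst → free catalyst + open intermediate (k = 920 M⁻¹ min⁻¹)
    free catalyst + open intermediate ⇌ catalyst intermediate (K = 7.20 M⁻¹, k = 6100 M⁻¹ min⁻¹)
    coupling partner + catalyst intermediate → free catalyst + product (k = 2190 M⁻¹ min⁻¹)
    precatalyst → free catalyst (k = 0.146 min⁻¹)

**Richer neighbour.** The neighbour charged with 0.13 M of coupling partner has, by the same scaling, a race number of 0.476, and the peak rule gives 24.2%. Open intermediate in that neighbour peaks at 28.7%, higher than reckoned, and at 6.00 h the neighbour holds 100% product with 62% of its own charge of coupling partner left.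

The data were computed from invented constants, and the scatter is random.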